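**Plan**

- Retrosynthesis: after removal of the 3'-O-MOM group, ring A is cut at four bonds, C4a–C5, C5–C6, C7–C8 and C8–C8a. This leads back to a (2S)-2-aryl-6-(diazoacetyl)-2,3-dihydropyran-4-one, which already holds rings C and B, and to the ynol ether MeO–C≡C–CH2CH=CMe2.
- Enabling feature: ring A is a pentasubstituted benzene whose atoms C4a (acyl), C5 (OH), C6 (prenyl), C7 (OMe), C8 (H) and C8a (O1) stand in exactly the order in which a vinylketene and an alkoxyalkyne assemble a resorcinol monoether.
- Ring C is cut at O1–C6 and C2–C3 (pyranone numbering) to the B-ring aldehyde and a bis-siloxydiene from methyl 2,4-dioxopentanoate. Ring B is cut at the aryl–geranyl bond, back to 2-bromoisovanillin and geranyl bromide.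
- Forward order: ring B is completed first (MOM ether, acetal, copper-mediated geranylation). Ring C arises second (catalytic asymmetric hetero-Diels–Alder), and its ester is turned into the diazoketone. Ring A arises last (benzannulation), and the MOM ether is removed at the end.
- Stereochemistry: the only stereocenter, C2 (S), is set by the titanium–(S)-BINOL catalyst when ring C forms and is carried through base-free steps. The E-alkene of the geranyl chain comes unchanged from geranyl bromide.

Key step: step 9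

Assumption: the titanium complex of (S)-BINOL is taken to steer the siloxydiene to the Si face of the aryl aldehyde (mirror image of the Re-face preference of the (R)-ligand in allyl- and enolsilane additions to benzaldehydes); if the sense proves opposite, (R)-BINOL is used and nothing else changes.

Abbreviation: Ar = 2-[(2E)-3,7-dimethylocta-2,6-dien-1-yl]-4-methoxy-3-(methoxymethoxy)phenyl.

**Route**

Step 1
Reactants: 1 2-bromo-3-hydroxy-4-methoxybenzaldehyde
Product: 2 2-bromo-4-methoxy-3-(methoxymethoxy)benzaldehyde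
Conditions: MOMCl, i-Pr2NEt, CH2Cl2, 0 °C → rt
Reagents that add atoms: chloromethyl methyl ether, `COCCl`
Why: Base-mediated O-alkylation of the phenol with the α-chloro ether (MOM ether formation) should be clean, and the MOM acetal later tolerates the organolithium, the titanium catalyst, tin hydroxide and the light and heat of the annulation without being prone to the silyl migration an ortho-lithiated silyl ether would suffer.

Step 2
Reactants: 2 2-bromo-4-methoxy-3-(methoxymethoxy)benzaldehyde
Product: 3 2-bromo-1-(dimethoxymethyl)-4-methoxy-3-(methoxymethoxy)benzene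
Conditions: HC(OMe)3, MeOH, PPTS (cat.), rt; Et3N quench
Reagents that add atoms: trimethyl orthoformate, `COC(OC)OC`
Why: Acid-catalysed acetalisation with the orthoformate as water scavenger masks the aldehyde against n-BuLi, and PPTS at room temperature is too weak an acid to cleave the aryl MOM ether.

Step 3
Reactants: 3 2-bromo-1-(dimethoxymethyl)-4-methoxy-3-(methoxymethoxy)benzene; 4 geranyl bromide
Product: 8 Ar–CHO (2-geranyl-4-methoxy-3-(methoxymethoxy)benzaldehyde), via aryllithium 5 (not isolated), via arylcopper 6 (not isolated), via geranylated dimethyl acetal 7 (not isolated)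
Conditions: n-BuLi, THF, −78 °C; CuBr·SMe2, −78 → −40 °C; 4, −78 → 0 °C; then 5% aq. oxalic acid, THF, rt
Reagents that add atoms: water, `O`
Why: Bromine–lithium exchange between the two coordinating ortho groups gives a stable aryllithium, transmetalation to copper makes the substitution of geranyl bromide selective for its primary carbon (organocopper allylation, SN2, E-alkene kept), and dilute oxalic acid then hydrolyses the dimethyl acetal without touching the MOM ether.

Step 4
Reactants: 9 methyl 2,4-dioxopentanoate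
Product: 10 methyl (2Z)-2,4-bis(trimethylsilyloxy)penta-2,4-dienoate
Conditions: TMSOTf (2.2 equiv), Et3N (2.5 equiv), Et2O, 0 °C → rt
Reagents that add atoms: trimethylsilyl trifluoromethanesulfonate, `C[Si](C)(C)OS(=O)(=O)C(F)(F)F`
Why: Soft enolisation with TMSOTf/Et3N silylates both the enol hydroxyl and the methyl ketone, the standard way to 2-siloxy-1,3-dienes of the Danishefsky type; the C2=C3 geometry is of no consequence because that carbon becomes sp2 C6 of the pyranone.

Step 5
Reactants: 8 Ar–CHO; 10 methyl (2Z)-2,4-bis(trimethylsilyloxy)penta-2,4-dienoate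
Product: 12 methyl (2S)-2-Ar-4-oxo-3,4-dihydro-2H-pyran-6-carboxylate, via silylated aldol adduct 11 (not isolated)
Conditions: (S)-BINOL (20 mol %), Ti(Oi-Pr)4 (10 mol %), 4 Å MS, Et2O, −20 °C → rt; then TFA, CH2Cl2, 0 °C (brief)
Reagents that add atoms: none
Why: A titanium–BINOL-catalysed formal hetero-Diels–Alder reaction (Mukaiyama aldol of the siloxydiene terminus with the aryl aldehyde, then acid-induced oxa-Michael addition–elimination with loss of both silyl groups) closes the dihydropyranone; C2 is set under catalyst control by attack on the Si face of the aldehyde and is untouched in the ring closure because its C–O bond stays intact.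

Step 6
Reactants: 12 methyl (2S)-2-Ar-4-oxo-3,4-dihydro-2H-pyran-6-carboxylate
Product: 14 (2S)-2-Ar-4-oxo-3,4-dihydro-2H-pyran-6-carboxylic acid, via trimethylstannyl ester 13 (not isolated)
Conditions: Me3SnOH, ClCH2CH2Cl, 70 °C; then cold 0.1 M aq. HCl wash
Reagents that add atoms: trimethyltin hydroxide, `C[Sn](C)(C)O`
Why: Trimethyltin hydroxide cleaves methyl esters by near-neutral acyl substitution, which avoids hydroxide-induced E1cB opening of the pyranone at C3/C2–O and so should preserve the C2 configuration.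

Step 7
Reactants: 14 (2S)-2-Ar-4-oxo-3,4-dihydro-2H-pyran-6-carboxylic acid
Product: 16 (2S)-2-Ar-6-(diazoacetyl)-2,3-dihydro-4H-pyran-4-one, via acid chloride 15 (not isolated)
Conditions: Me2C=C(Cl)NMe2, CH2Cl2, 0 °C → rt; then added to CH2N2 (excess), Et2O, −10 → 0 °C; N2 purge
Reagents that add atoms: diazomethane, `C=[N+]=[N-]`
Why: Arndt–Eistert-type acylation of diazomethane: the α-chloroenamine gives the acid chloride without releasing HCl (safe for the MOM ether and the trisubstituted alkenes), a second equivalent of diazomethane takes up the HCl of the acylation, and low temperature with short contact keeps dipolar cycloaddition to the ring alkene from competing.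

Step 8
Reactants: 17 2-chloro-1,1-dimethoxyethane; 18 prenyl bromide
Product: 20 1-methoxy-5-methylhex-4-en-1-yne, via sodium methoxyacetylide 19 (not isolated)
Conditions: NaNH2 (3.0 equiv), liq. NH3, −40 °C; then 18, −40 → −33 °C; NH3 evaporated, pentane/H2O
Reagents that add atoms: none
Why: Sodium amide removes methanol and then HCl from the α-chloro acetal and deprotonates the methoxyacetylene formed, and the acetylide is C-alkylated in the same flask by the primary allylic bromide (SN2 alkylation of an alkoxyacetylide, the standard route to 1-alkoxy-1-alkynes); the methyl ether is chosen because it cannot fragment by a retro-ene path on later heating.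

Step 9
Reactants: 16 (2S)-2-Ar-6-(diazoacetyl)-2,3-dihydro-4H-pyran-4-one; 20 1-methoxy-5-methylhex-4-en-1-yne
Product: 25 (2S)-2-Ar-5-hydroxy-7-methoxy-6-(3-methylbut-2-en-1-yl)-2,3-dihydro-4H-chromen-4-one, via vinylketene 21 (not isolated), via vinylcyclobutenone 22 (not isolated), via dienylketene 23 (not isolated), via keto tautomer 24 (not isolated)
Conditions: 20 (2 equiv), degassed ClCH2CH2Cl (0.05 M), blue LED (420–450 nm), 20 °C; then 80 °C
Reagents that add atoms: none
Why: Proposed new method: irradiation at a wavelength absorbed only by the diazo chromophore should trigger Wolff rearrangement, in which pyranone C6 shifts to the diazo carbon (C8–C8a) to give vinylketene 21; its ketene carbon is attacked by the nucleophilic, prenyl-bearing carbon of the ynol ether in a regioselective [2+2] cycloaddition (C5–C6 and C7–C8) to give 3-methoxy-4-vinylcyclobutenone 22, which on warming opens by 4π electrocyclic ring opening to dienylketene 23. Ring A then closes by thermal 6π electrocyclisation of 23 onto the pyranone α-carbon (C4a–C5), and enolisation of the β-dicarbonyl-type dienone 24 gives the hydrogen-bonded 5-phenol. The closest known reaction type is the second-generation Danheiser benzannulation of α′-diazo-α,β-enones with alkoxy- and siloxyalkynes; new here is a vinylketene whose vinyl unit is the β-oxygenated C5=C6 bond of a dihydropyran-4-one, which should leave the pericyclic sequence unchanged because the ring oxygen and the C4 carbonyl are only substituents on the triene. No stereocenter that survives is created (C4 of 22 and C4a of 24 are lost on ring opening and aromatisation), and C2 lies outside every bond change, so its S configuration should be carried through under neutral conditions. The step needs regioselectivity (OH at C5, prenyl at C6, OMe at C7, H at C8), secured by the polarisation of the ynol ether, and chemoselectivity, secured by the excess of the electron-rich alkyne over the three unactivated trisubstituted alkenes and by visible light that excites the diazo group and not the enone.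

Step 10
Reactants: 25 (2S)-2-Ar-5-hydroxy-7-methoxy-6-(3-methylbut-2-en-1-yl)-2,3-dihydro-4H-chromen-4-one
Product: 26 (2S)-2-{2-[(2E)-3,7-dimethylocta-2,6-dien-1-yl]-3-hydroxy-4-methoxyphenyl}-5-hydroxy-7-methoxy-6-(3-methylbut-2-en-1-yl)-2,3-dihydro-4H-chromen-4-one
Conditions: 3 M aq. HCl, MeOH, 40 °C
Reagents that add atoms: none
Why: Acid-catalysed solvolysis of the MOM acetal in methanol is non-basic and so avoids retro-oxa-Michael opening of the flavanone (the racemisation path at C2), and it is mild enough that cyclisation of the ortho-prenyl and ortho-geranyl phenols to chromans should not compete.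

**Compound list**

1 | 2-bromo-3-hydroxy-4-methoxybenzaldehyde | `COc1ccc(C=O)c(Br)c1O` | starting material
2 | 2-bromo-4-methoxy-3-(methoxymethoxy)benzaldehyde | `COCOc1c(Br)c(C=O)ccc1OC` | intermediate
3 | 2-bromo-1-(dimethoxymethyl)-4-methoxy-3-(methoxymethoxy)benzene | `COCOc1c(Br)c(C(OC)OC)ccc1OC` | intermediate
4 | geranyl bromide, (2E)-1-bromo-3,7-dimethylocta-2,6-diene | `CC(C)=CCC/C(C)=C/CBr` | starting material
5 | [6-(dimethoxymethyl)-3-methoxy-2-(methoxymethoxy)phenyl]lithium (formed in situ) | `[Li]c1c(C(OC)OC)ccc(OC)c1OCOC` | intermediate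
6 | [6-(dimethoxymethyl)-3-methoxy-2-(methoxymethoxy)phenyl]copper (formed in situ) | `[Cu]c1c(C(OC)OC)ccc(OC)c1OCOC` | intermediate
7 | Ar–CH(OMe)2, 1-(dimethoxymethyl)-2-geranyl-4-methoxy-3-(methoxymethoxy)benzene (not isolated) | `COCOc1c(C/C=C(\C)CCC=C(C)C)c(C(OC)OC)ccc1OC` | intermediate
8 | Ar–CHO, 2-[(2E)-3,7-dimethylocta-2,6-dien-1-yl]-4-methoxy-3-(methoxymethoxy)benzaldehyde | `COCOc1c(C/C=C(\C)CCC=C(C)C)c(C=O)ccc1OC` | intermediate
9 | methyl 2,4-dioxopentanoate | `COC(=O)C(=O)CC(C)=O` | starting material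
10 | methyl (2Z)-2,4-bis(trimethylsilyloxy)penta-2,4-dienoate | `COC(=O)/C(O[Si](C)(C)C)=C/C(=C)O[Si](C)(C)C` | intermediate
11 | methyl (2Z,6S)-6-Ar-4-oxo-2,6-bis(trimethylsilyloxy)hex-2-enoate (not isolated) | `COc1ccc([C@H](CC(=O)/C=C(\O[Si](C)(C)C)C(=O)OC)O[Si](C)(C)C)c(C/C=C(\C)CCC=C(C)C)c1OCOC` | intermediate
12 | methyl (2S)-2-Ar-4-oxo-3,4-dihydro-2H-pyran-6-carboxylate | `COc1ccc([C@@H]2CC(=O)C=C(C(=O)OC)O2)c(C/C=C(\C)CCC=C(C)C)c1OCOC` | intermediate
13 | trimethylstannyl (2S)-2-Ar-4-oxo-3,4-dihydro-2H-pyran-6-carboxylate (not isolated) | `COc1ccc([C@@H]2CC(=O)C=C(C(=O)O[Sn](C)(C)C)O2)c(C/C=C(\C)CCC=C(C)C)c1OCOC` | intermediate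
14 | (2S)-2-Ar-4-oxo-3,4-dihydro-2H-pyran-6-carboxylic acid | `COc1ccc([C@@H]2CC(=O)C=C(C(=O)O)O2)c(C/C=C(\C)CCC=C(C)C)c1OCOC` | intermediate
15 | (2S)-2-Ar-4-oxo-3,4-dihydro-2H-pyran-6-carbonyl chloride (not isolated) | `COc1ccc([C@@H]2CC(=O)C=C(C(=O)Cl)O2)c(C/C=C(\C)CCC=C(C)C)c1OCOC` | intermediate
16 | (2S)-2-Ar-6-(diazoacetyl)-2,3-dihydro-4H-pyran-4-one | `COc1ccc([C@@H]2CC(=O)C=C(C(=O)C=[N+]=[N-])O2)c(C/C=C(\C)CCC=C(C)C)c1OCOC` | intermediate
17 | 2-chloro-1,1-dimethoxyethane (chloroacetaldehyde dimethyl acetal) | `COC(CCl)OC` | starting material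
18 | prenyl bromide, 1-bromo-3-methylbut-2-ene | `CC(C)=CCBr` | starting material
19 | sodium methoxyacetylide (formed in situ) | `[Na+].[C-]#COC` | intermediate
20 | 1-methoxy-5-methylhex-4-en-1-yne | `COC#CCC=C(C)C` | intermediate
21 | vinylketene, (2S)-2-Ar-6-(2-oxoethenyl)-2,3-dihydro-4H-pyran-4-one (not isolated) | `COc1ccc([C@@H]2CC(=O)C=C(C=C=O)O2)c(C/C=C(\C)CCC=C(C)C)c1OCOC` | intermediate
22 | vinylcyclobutenone, (2S)-2-Ar-6-[2-methoxy-3-(3-methylbut-2-en-1-yl)-4-oxocyclobut-2-en-1-yl]-2,3-dihydro-4H-pyran-4-one, cyclobutenone CH of either configuration (not isolated) | `COc1ccc([C@@H]2CC(=O)C=C(C3C(=O)C(CC=C(C)C)=C3OC)O2)c(C/C=C(\C)CCC=C(C)C)c1OCOC` | intermediate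
23 | dienylketene, (2S)-2-Ar-6-[(1E)-2-methoxy-3-(3-methylbut-2-en-1-yl)-4-oxobuta-1,3-dien-1-yl]-2,3-dihydro-4H-pyran-4-one (not isolated) | `COc1ccc([C@@H]2CC(=O)C=C(/C=C(\C(CC=C(C)C)=C=O)OC)O2)c(C/C=C(\C)CCC=C(C)C)c1OCOC` | intermediate
24 | keto tautomer of 25, (2S)-2-Ar-7-methoxy-6-(3-methylbut-2-en-1-yl)-2,3-dihydrochromene-4,5(4aH)-dione, C4a of either configuration (not isolated) | `COc1ccc([C@@H]2CC(=O)C3C(=O)C(CC=C(C)C)=C(OC)C=C3O2)c(C/C=C(\C)CCC=C(C)C)c1OCOC` | intermediate
25 | (2S)-2-Ar-5-hydroxy-7-methoxy-6-(3-methylbut-2-en-1-yl)-2,3-dihydro-4H-chromen-4-one (flavanone 3'-MOM ether) | `COc1ccc([C@@H]2CC(=O)c3c(cc(OC)c(CC=C(C)C)c3O)O2)c(C/C=C(\C)CCC=C(C)C)c1OCOC` | intermediate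
26 | (2S)-2-{2-[(2E)-3,7-dimethylocta-2,6-dien-1-yl]-3-hydroxy-4-methoxyphenyl}-5-hydroxy-7-methoxy-6-(3-methylbut-2-en-1-yl)-2,3-dihydro-4H-chromen-4-one | `COc1ccc([C@@H]2CC(=O)c3c(cc(OC)c(CC=C(C)C)c3O)O2)c(C/C=C(\C)CCC=C(C)C)c1O` | target

**Step count**

Total step count: 10. Longest linear sequence: 8 steps (steps 1, 2, 3, 5, 6, 7, 9, 10); steps 4 and 8 are side branches.

**Steps most likely to fail**

1. Step 9.
What may go wrong: the photogenerated carbene may be diverted into insertion or cyclopropanation at the side-chain alkenes before the 1,2-shift; the β-oxygenated vinylketene may dimerise or add sluggishly to the ynol ether; or the sequence may stall at the cyclobutenone.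
Fallback (known chemistry; ring A is brought in as a preformed acetophenone): it sets out from aldehyde 8 and comes back to the route at target 26. Commercial 1-(2,6-dihydroxy-4-methoxyphenyl)ethanone is mono-protected (MOMCl, i-Pr2NEt) to 1-[2-hydroxy-4-methoxy-6-(methoxymethoxy)phenyl]ethanone F1. O-Prenylation (prenyl bromide, K2CO3, acetone) gives 1-[4-methoxy-2-(methoxymethoxy)-6-(3-methylbut-2-en-1-yloxy)phenyl]ethanone F2. Heating F2 in N,N-diethylaniline (about 200 °C) should bring about a para-Claisen–Cope rearrangement that places the prenyl group para to the freed phenol, between OMe and OMOM, giving 1-[6-hydroxy-4-methoxy-2-(methoxymethoxy)-3-(3-methylbut-2-en-1-yl)phenyl]ethanone F3. Claisen–Schmidt condensation of F3 with 8 (KOH, EtOH) should give the chalcone (2E)-3-Ar-1-[6-hydroxy-4-methoxy-2-(methoxymethoxy)-3-(3-methylbut-2-en-1-yl)phenyl]prop-2-en-1-one F4. Because only the phenol next to the ring hydrogen is free, oxa-Michael closure (NaOAc, EtOH, reflux) can give only the 6-prenyl isomer, racemic 2-Ar-7-methoxy-5-(methoxymethoxy)-6-(3-methylbut-2-en-1-yl)-2,3-dihydro-4H-chromen-4-one F5. Kinetic resolution by asymmetric transfer hydrogenation ((R,R)-TsDPEN–Rh(III), HCO2H/Et3N; ligand antipode chosen by the usual aryl ketone model) is expected to leave (2S)-2-Ar-7-methoxy-5-(methoxymethoxy)-6-(3-methylbut-2-en-1-yl)-2,3-dihydro-4H-chromen-4-one F6 untouched. The (2R)-enantiomer is reduced to the cis-alcohol (2R,4R)-2-Ar-7-methoxy-5-(methoxymethoxy)-6-(3-methylbut-2-en-1-yl)-3,4-dihydro-2H-chromen-4-ol F7, which is separated by chromatography. F6 then loses both MOM groups under the conditions of step 10 to give 26.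

2. Step 5.
What may go wrong: the ester-attenuated diene may add too slowly to the hindered, electron-rich aldehyde; facial selectivity may be poor next to the ortho-geranyl group; and the acidic ring closure may cost part of the MOM ether.
Fallback: it sets out from aldehyde 8 and comes back at 12. A direct aldol reaction of 8 with acetone under a D-prolinamide organocatalyst (Si-face attack, the mirror image of the (R)-aldols that L-proline catalysts give with aryl aldehydes) should give (4S)-4-Ar-4-hydroxybutan-2-one F8. Silylation (TESCl, imidazole) gives (4S)-4-Ar-4-(triethylsilyloxy)butan-2-one F9. Kinetic enolisation of the methyl group (LiHMDS, THF, −78 °C) and Claisen condensation with dimethyl oxalate give methyl (6S)-6-Ar-2,4-dioxo-6-(triethylsilyloxy)hexanoate F10. TFA in wet CH2Cl2 at 0 °C removes the silyl group, and the δ-hydroxy diketo ester cyclises with loss of water to 12, the carbinol C–O bond staying intact.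

3. Step 8.
What may go wrong: ammonolysis or elimination of prenyl bromide; amide-induced propargyl–allenyl isomerisation of the skipped enyne; and loss of the volatile, acid-labile ynol ether on isolation.
Fallback: it sets out from diazoketone 16 and comes back at 25. Ethyl 4-methylpent-3-enoate is homologated to the lithium ynolate (CH2Br2/LiTMP, then LiHMDS and n-BuLi; Kowalski ester homologation) and O-silylated (TIPSCl) to triisopropyl[(5-methylhex-4-en-1-yn-1-yl)oxy]silane F11, a siloxyalkyne of the class most used in this benzannulation. Under the conditions of step 9, 16 and F11 should give (2S)-2-Ar-5-hydroxy-6-(3-methylbut-2-en-1-yl)-7-(triisopropylsilyloxy)-2,3-dihydro-4H-chromen-4-one F12. TBAF buffered with AcOH (to avoid base-induced opening of the flavanone) frees (2S)-2-Ar-5,7-dihydroxy-6-(3-methylbut-2-en-1-yl)-2,3-dihydro-4H-chromen-4-one F13. Diazomethane then methylates only the 7-OH, the 5-OH being locked in a hydrogen bond to C4=O, which returns 25.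

**Further compounds**

F1 | step 9 | 1-[2-hydroxy-4-methoxy-6-(methoxymethoxy)phenyl]ethanone | `CC(=O)c1c(O)cc(OC)cc1OCOC`
F2 | step 9 | 1-[4-methoxy-2-(methoxymethoxy)-6-(3-methylbut-2-en-1-yloxy)phenyl]ethanone | `CC(=O)c1c(OCC=C(C)C)cc(OC)cc1OCOC`
F3 | step 9 | 1-[6-hydroxy-4-methoxy-2-(methoxymethoxy)-3-(3-methylbut-2-en-1-yl)phenyl]ethanone | `CC(=O)c1c(O)cc(OC)c(CC=C(C)C)c1OCOC`
F4 | step 9 | (2E)-3-Ar-1-[6-hydroxy-4-methoxy-2-(methoxymethoxy)-3-(3-methylbut-2-en-1-yl)phenyl]prop-2-en-1-one | `COCOc1c(CC=C(C)C)c(OC)cc(O)c1C(=O)/C=C/c1ccc(OC)c(OCOC)c1C/C=C(\C)CCC=C(C)C`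
F5 | step 9 | racemic 2-Ar-7-methoxy-5-(methoxymethoxy)-6-(3-methylbut-2-en-1-yl)-2,3-dihydro-4H-chromen-4-one | `COc1ccc(C2CC(=O)c3c(cc(OC)c(CC=C(C)C)c3OCOC)O2)c(C/C=C(\C)CCC=C(C)C)c1OCOC`
F6 | step 9 | (2S)-2-Ar-7-methoxy-5-(methoxymethoxy)-6-(3-methylbut-2-en-1-yl)-2,3-dihydro-4H-chromen-4-one | `COc1ccc([C@@H]2CC(=O)c3c(cc(OC)c(CC=C(C)C)c3OCOC)O2)c(C/C=C(\C)CCC=C(C)C)c1OCOC`
F7 | step 9 | (2R,4R)-2-Ar-7-methoxy-5-(methoxymethoxy)-6-(3-methylbut-2-en-1-yl)-3,4-dihydro-2H-chromen-4-ol | `COc1ccc([C@H]2C[C@@H](O)c3c(cc(OC)c(CC=C(C)C)c3OCOC)O2)c(C/C=C(\C)CCC=C(C)C)c1OCOC`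
F8 | step 5 | (4S)-4-Ar-4-hydroxybutan-2-one | `CC(=O)C[C@H](O)c1ccc(OC)c(OCOC)c1C/C=C(\C)CCC=C(C)C`
F9 | step 5 | (4S)-4-Ar-4-(triethylsilyloxy)butan-2-one | `CC(=O)C[C@H](O[Si](CC)(CC)CC)c1ccc(OC)c(OCOC)c1C/C=C(\C)CCC=C(C)C`
F10 | step 5 | methyl (6S)-6-Ar-2,4-dioxo-6-(triethylsilyloxy)hexanoate | `COC(=O)C(=O)CC(=O)C[C@H](O[Si](CC)(CC)CC)c1ccc(OC)c(OCOC)c1C/C=C(\C)CCC=C(C)C`
F11 | step 8 | triisopropyl[(5-methylhex-4-en-1-yn-1-yl)oxy]silane | `CC(C)=CCC#CO[Si](C(C)C)(C(C)C)C(C)C`
F12 | step 8 | (2S)-2-Ar-5-hydroxy-6-(3-methylbut-2-en-1-yl)-7-(triisopropylsilyloxy)-2,3-dihydro-4H-chromen-4-one | `COc1ccc([C@@H]2CC(=O)c3c(cc(O[Si](C(C)C)(C(C)C)C(C)C)c(CC=C(C)C)c3O)O2)c(C/C=C(\C)CCC=C(C)C)c1OCOC`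
F13 | step 8 | (2S)-2-Ar-5,7-dihydroxy-6-(3-methylbut-2-en-1-yl)-2,3-dihydro-4H-chromen-4-one | `COc1ccc([C@@H]2CC(=O)c3c(cc(O)c(CC=C(C)C)c3O)O2)c(C/C=C(\C)CCC=C(C)C)c1OCOC`
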